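## Retrosynthetic overview

1. Target 25 ⇐ phenol desilylation and acetylation of the bridgehead alcohol of furofuranol 23.
2. 23 ⇐ acid-mediated benzylic cycloetherification (C-2–O-3; ring B, closed last) of triol 22 ⇐ aryl Grignard 21 + 1-hydroxy lactol 18.
3. 18 ⇐ bridgehead enolate hydroxylation of cis-fused lactone 15 (the ring fusion dictates C-1) ⇐ lactol 14 ⇐ dithiane 12.
4. 12 (C-6–O-7; ring A, closed first, by SN1 cycloetherification) ⇐ triol 11 ⇐ lactone acetal 10.
5. 10 ⇐ one-pot Michael/aldol: 2-lithio-1,3-dithiane + (5R)-menthyloxybutenolide 5 (C-1–C-2), then lithium enolate + veratraldehyde 7 (C-5–C-6, the fragment union); 5 ⇐ furfural + l-menthol.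

Convention: locants C-1 to C-8 are those of the target's 3,7-dioxabicyclo[3.3.0]octane core (C-1 acetoxy bridgehead, C-2 guaiacyl carbon, C-5 CH bridgehead, C-6 veratryl carbon); the target is (1S,2R,5R,6S), both aryl groups exo. "l-Menthyl" = (1R,2S,5R)-2-isopropyl-5-methylcyclohexyl.

Assumption: carbinol and lactol centres that are later ionised or oxidised (C-6 in 10 and 11; C-2 in 14, 18 and 22) are carried as epimer mixtures and left undefined in their SMILES.

## Route

Step 1
Reactants: 1 furfural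
Product: 3 5-hydroxyfuran-2(5H)-one (racemic hemiacetal), via furfural endoperoxide 2 (not isolated)
Conditions: O2, methylene blue (cat.), MeOH, hν (visible), rt
Reagents that add atoms: oxygen, O=O
Why: Schenck-type photooxygenation, in which singlet oxygen adds [4+2] to the furan and methanolysis of the endoperoxide expels the formyl carbon as methyl formate.

Step 2
Reactants: 3 5-hydroxyfuran-2(5H)-one; 4 l-menthol
Product: 5 (5R)-5-(l-menthyloxy)furan-2(5H)-one
Conditions: TsOH·H2O (cat.), toluene, reflux (Dean–Stark); crystallise from petroleum ether at −20 °C; re-equilibrate mother liquor (cat. TsOH) and recrystallise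
Reagents that add atoms: none
Why: Acid-catalysed acetalisation with the chiral-pool alcohol, where the two C-5 epimers interconvert through the oxocarbenium ion and the crystalline (5R)-epimer is harvested by crystallisation-induced diastereomer transformation.

Step 3
Reactants: 5 (5R)-5-(l-menthyloxy)furan-2(5H)-one; 6 1,3-dithiane; 7 3,4-dimethoxybenzaldehyde
Product: 10 (3S,4R,5R)-3-[(3,4-dimethoxyphenyl)(hydroxy)methyl]-4-(1,3-dithian-2-yl)-5-(l-menthyloxy)dihydrofuran-2(3H)-one (carbinol epimers), via 2-lithio-1,3-dithiane 8 (not isolated), via lithium enolate 9 (not isolated)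
Conditions: 6, n-BuLi, THF, −30 °C, 2 h; 5, −78 °C, 2 h; 7, −78 °C, 2 h; AcOH quench at −78 °C
Reagents that add atoms: none
Why: Tandem Michael–aldol reaction in which the sulfur-stabilised carbanion adds to the butenolide anti to the menthyloxy group (sets C-1) and the resulting lithium enolate adds to the aldehyde anti to the new β-substituent (sets C-5).

Step 4
Reactants: 10 lactone acetal
Product: 11 (2R,3R)-2-[(3,4-dimethoxyphenyl)(hydroxy)methyl]-3-(1,3-dithian-2-yl)butane-1,4-diol (carbinol epimers)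
Conditions: LiAlH4 (4 equiv), THF, 0 °C → reflux; aqueous work-up
Reagents that add atoms: none
Why: Hydride reduction of the lactone carbonyl and of the acetal (masked aldehyde) carbon gives the 1,4-diol and releases the menthol auxiliary without touching C-1 or C-5.

Step 5
Reactants: 11 dithianyl triol
Product: 12 [(2S,3R,4R)-2-(3,4-dimethoxyphenyl)-4-(1,3-dithian-2-yl)tetrahydrofuran-3-yl]methanol
Conditions: TsOH·H2O (10 mol %), CH2Cl2 (0.02 M), rt
Reagents that add atoms: none
Why: Acid-catalysed SN1 cycloetherification through the veratryl cation, in which only the C-8 hydroxyl can close a five-membered ring and the aryl group settles trans to the neighbouring CH2OH, so both carbinol epimers converge on (6S).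

Step 6
Reactants: 12 dithianyl tetrahydrofuran alcohol
Product: 14 (1R,5R,6S)-6-(3,4-dimethoxyphenyl)-3,7-dioxabicyclo[3.3.0]octan-2-ol (anomer mixture), via hydroxy aldehyde 13 (not isolated)
Conditions: I2, NaHCO3, acetone/H2O (5:1), 0 °C
Reagents that add atoms: water, O
Why: Iodine-mediated oxidative dithioacetal hydrolysis unmasks the C-2 aldehyde, which is captured at once by the cis C-4 hydroxyl as the cis-fused lactol, so C-1 cannot epimerise productively.

Step 7
Reactants: 14 bicyclic lactol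
Product: 15 (1R,5R,6S)-6-(3,4-dimethoxyphenyl)-3,7-dioxabicyclo[3.3.0]octan-2-one
Conditions: TEMPO (10 mol %), PhI(OAc)2 (1.5 equiv), CH2Cl2, rt
Reagents that add atoms: none
Why: Oxoammonium (TEMPO/PhI(OAc)2) oxidation of the lactol to the γ-lactone leaves the electron-rich arene and the benzylic ether untouched.

Step 8
Reactants: 15 bicyclic lactone
Product: 17 (1S,5R,6S)-6-(3,4-dimethoxyphenyl)-1-hydroxy-3,7-dioxabicyclo[3.3.0]octan-2-one, via potassium enolate 16 (not isolated)
Conditions: KN(SiMe3)2 (1.2 equiv), THF, −78 °C, 30 min; trans-2-(phenylsulfonyl)-3-phenyloxaziridine (1.5 equiv), −78 °C; AcOH quench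
Reagents that add atoms: trans-2-(phenylsulfonyl)-3-phenyloxaziridine (Davis oxaziridine), O=S(=O)(c1ccccc1)N1OC1c1ccccc1
Why: Davis enolate α-hydroxylation at the bridgehead, where the bicyclo[3.3.0] skeleton can only remain cis-fused, so oxygen replaces H-1 with retention on the convex face and fixes C-1 as S.

Step 9
Reactants: 17 hydroxy lactone
Product: 18 (1S,5R,6S)-6-(3,4-dimethoxyphenyl)-3,7-dioxabicyclo[3.3.0]octane-1,2-diol (anomer mixture)
Conditions: i-Bu2AlH (2.5 equiv), CH2Cl2, −78 °C; aq. KNaC4H4O6 work-up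
Reagents that add atoms: none
Why: Partial reduction of the lactone to the lactol, because the aluminium hemiacetal is stable at −78 °C and collapses only on work-up.

Step 10
Reactants: 19 4-bromo-2-methoxyphenol
Product: 20 (4-bromo-2-methoxyphenoxy)triisopropylsilane
Conditions: i-Pr3SiCl, imidazole, DMF, rt
Reagents that add atoms: triisopropylsilyl chloride, CC(C)[Si](Cl)(C(C)C)C(C)C
Why: Imidazole-promoted silylation protects the phenol as a bulky silyl ether that survives the Grignard, acid and acylation steps and is removed by fluoride at the end.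

Step 11
Reactants: 20 (4-bromo-2-methoxyphenoxy)triisopropylsilane; 18 hydroxy lactol
Product: 22 (3S,4R,5S)-5-(3,4-dimethoxyphenyl)-4-(hydroxymethyl)-3-{hydroxy[3-methoxy-4-(triisopropylsilyloxy)phenyl]methyl}tetrahydrofuran-3-ol (carbinol epimers), via aryl Grignard reagent 21 (not isolated)
Conditions: 20 (4 equiv), Mg turnings, THF, 50 °C; then 18, 0 °C → rt; H2O quench
Reagents that add atoms: none
Why: Grignard addition to the open hydroxy-aldehyde tautomer of the lactol after two equivalents have deprotonated the OH groups, with Cram-chelate control favouring the (R)-carbinol although either epimer is usable.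

Step 12
Reactants: 22 triol
Product: 23 (1S,2R,5R,6S)-6-(3,4-dimethoxyphenyl)-2-[3-methoxy-4-(triisopropylsilyloxy)phenyl]-3,7-dioxabicyclo[3.3.0]octan-1-ol
Conditions: CSA (10 mol %), CH2Cl2, 0 °C
Reagents that add atoms: none
Why: Acid-catalysed SN1 cycloetherification via the para-siloxy-stabilised benzylic cation, trapped 5-exo by the C-4 hydroxyl with the aryl group on the convex (exo) face, which sets C-2 as R.

Step 13
Reactants: 23 furofuranol
Product: 24 (1S,2R,5R,6S)-6-(3,4-dimethoxyphenyl)-2-[3-methoxy-4-(triisopropylsilyloxy)phenyl]-3,7-dioxabicyclo[3.3.0]oct-1-yl acetate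
Conditions: Ac2O (5 equiv), Et3N, DMAP (0.3 equiv), CH2Cl2, 40 °C
Reagents that add atoms: acetic anhydride, CC(=O)OC(C)=O
Why: DMAP-catalysed (Steglich-type) acylation of the hindered tertiary alcohol, the only acylable group left in 23.

Step 14
Reactants: 24 silyl-protected acetate
Product: 25 (1S,2R,5R,6S)-6-(3,4-dimethoxyphenyl)-2-(4-hydroxy-3-methoxyphenyl)-3,7-dioxabicyclo[3.3.0]oct-1-yl acetate (target)
Conditions: Bu4NF, AcOH (1:1), THF, 0 °C
Reagents that add atoms: none
Why: Fluoride-mediated desilylation of the aryl silyl ether, buffered with acetic acid so that the tertiary acetate and both benzylic ethers survive.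

## Compound list

1 | furfural | O=Cc1ccco1 | starting material
2 | furfural endoperoxide (2,3,7-trioxabicyclo[2.2.1]hept-5-ene-1-carbaldehyde) | O=CC12C=CC(OO1)O2 | intermediate (not isolated)
3 | 5-hydroxyfuran-2(5H)-one (racemic) | O=C1C=CC(O)O1 | intermediate
4 | l-menthol, (1R,2S,5R) | CC(C)[C@@H]1CC[C@@H](C)C[C@H]1O | starting material
5 | (5R)-5-(l-menthyloxy)furan-2(5H)-one | O=C1C=C[C@H](O[C@@H]2C[C@H](C)CC[C@H]2C(C)C)O1 | intermediate
6 | 1,3-dithiane | C1CSCSC1 | starting material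
7 | 3,4-dimethoxybenzaldehyde | COc1ccc(C=O)cc1OC | starting material
8 | 2-lithio-1,3-dithiane | [Li]C1SCCCS1 | intermediate (not isolated)
9 | lithium (4R,5R)-4-(1,3-dithian-2-yl)-5-(l-menthyloxy)-4,5-dihydrofuran-2-olate | [Li]OC1=C[C@@H](C2SCCCS2)[C@H](O[C@@H]3C[C@H](C)CC[C@H]3C(C)C)O1 | intermediate (not isolated)
10 | (3S,4R,5R)-3-[(3,4-dimethoxyphenyl)(hydroxy)methyl]-4-(1,3-dithian-2-yl)-5-(l-menthyloxy)dihydrofuran-2(3H)-one, carbinol epimers | O=C1O[C@@H](O[C@@H]2C[C@H](C)CC[C@H]2C(C)C)[C@H](C3SCCCS3)[C@H]1C(O)c4ccc(OC)c(OC)c4 | intermediate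
11 | (2R,3R)-2-[(3,4-dimethoxyphenyl)(hydroxy)methyl]-3-(1,3-dithian-2-yl)butane-1,4-diol, carbinol epimers | OC[C@@H]([C@H](CO)C1SCCCS1)C(O)c1ccc(OC)c(OC)c1 | intermediate
12 | [(2S,3R,4R)-2-(3,4-dimethoxyphenyl)-4-(1,3-dithian-2-yl)tetrahydrofuran-3-yl]methanol | OC[C@@H]1[C@@H](c2ccc(OC)c(OC)c2)OC[C@@H]1C1SCCCS1 | intermediate
13 | (3R,4R,5S)-5-(3,4-dimethoxyphenyl)-4-(hydroxymethyl)tetrahydrofuran-3-carbaldehyde | OC[C@@H]1[C@@H](c2ccc(OC)c(OC)c2)OC[C@@H]1C=O | intermediate (not isolated)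
14 | (1R,5R,6S)-6-(3,4-dimethoxyphenyl)-3,7-dioxabicyclo[3.3.0]octan-2-ol, anomer mixture | OC1OC[C@@H]2[C@@H](c3ccc(OC)c(OC)c3)OC[C@H]12 | intermediate
15 | (1R,5R,6S)-6-(3,4-dimethoxyphenyl)-3,7-dioxabicyclo[3.3.0]octan-2-one | O=C1OC[C@@H]2[C@@H](c3ccc(OC)c(OC)c3)OC[C@H]12 | intermediate
16 | potassium (5R,6S)-6-(3,4-dimethoxyphenyl)-3,7-dioxabicyclo[3.3.0]oct-1-en-2-olate | [K]OC1=C2CO[C@H](c3ccc(OC)c(OC)c3)[C@H]2CO1 | intermediate (not isolated)
17 | (1S,5R,6S)-6-(3,4-dimethoxyphenyl)-1-hydroxy-3,7-dioxabicyclo[3.3.0]octan-2-one | O=C1OC[C@@H]2[C@@H](c3ccc(OC)c(OC)c3)OC[C@]12O | intermediate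
18 | (1S,5R,6S)-6-(3,4-dimethoxyphenyl)-3,7-dioxabicyclo[3.3.0]octane-1,2-diol, anomer mixture | OC1OC[C@@H]2[C@@H](c3ccc(OC)c(OC)c3)OC[C@]12O | intermediate
19 | 4-bromo-2-methoxyphenol | COc1cc(Br)ccc1O | starting material
20 | (4-bromo-2-methoxyphenoxy)triisopropylsilane | COc1cc(Br)ccc1O[Si](C(C)C)(C(C)C)C(C)C | intermediate
21 | [3-methoxy-4-(triisopropylsilyloxy)phenyl]magnesium bromide | Br[Mg]c1ccc(O[Si](C(C)C)(C(C)C)C(C)C)c(OC)c1 | intermediate (not isolated)
22 | (3S,4R,5S)-5-(3,4-dimethoxyphenyl)-4-(hydroxymethyl)-3-{hydroxy[3-methoxy-4-(triisopropylsilyloxy)phenyl]methyl}tetrahydrofuran-3-ol, carbinol epimers | OC[C@@H]1[C@@H](c2ccc(OC)c(OC)c2)OC[C@]1(O)C(O)c1ccc(O[Si](C(C)C)(C(C)C)C(C)C)c(OC)c1 | intermediate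
23 | (1S,2R,5R,6S)-6-(3,4-dimethoxyphenyl)-2-[3-methoxy-4-(triisopropylsilyloxy)phenyl]-3,7-dioxabicyclo[3.3.0]octan-1-ol | COc1cc([C@H]2OC[C@@H]3[C@@H](c4ccc(OC)c(OC)c4)OC[C@]23O)ccc1O[Si](C(C)C)(C(C)C)C(C)C | intermediate
24 | (1S,2R,5R,6S)-6-(3,4-dimethoxyphenyl)-2-[3-methoxy-4-(triisopropylsilyloxy)phenyl]-3,7-dioxabicyclo[3.3.0]oct-1-yl acetate | COc1cc([C@H]2OC[C@@H]3[C@@H](c4ccc(OC)c(OC)c4)OC[C@]23OC(C)=O)ccc1O[Si](C(C)C)(C(C)C)C(C)C | intermediate
25 | (1S,2R,5R,6S)-6-(3,4-dimethoxyphenyl)-2-(4-hydroxy-3-methoxyphenyl)-3,7-dioxabicyclo[3.3.0]oct-1-yl acetate | COc1cc([C@H]2OC[C@@H]3[C@@H](c4ccc(OC)c(OC)c4)OC[C@]23OC(C)=O)ccc1O | target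

## Summary

Total step count: 14. Longest linear sequence: 13 steps (steps 1–9 and 11–14, from furfural); step 10 is a one-step side branch.

Steps most likely to fail, each with a fallback:

Step 3 (tandem Michael–aldol). The parent dithiane anion may add partly 1,2 to the lactone carbonyl, or the enolate may not be captured cleanly by the aldehyde. The fallback sets out from 5 and comes back at 14; it splits the tandem reaction and uses a vinyl group as the masked C-2 aldehyde. CuBr·SMe2-catalysed conjugate addition of CH2=CHMgBr (Me3SiCl, THF, −78 °C) to 5, anti to the menthyloxy group, gives (4S,5R)-4-ethenyl-5-(l-menthyloxy)dihydrofuran-2(3H)-one F1. Its lithium enolate (LiN(i-Pr)2, THF, −78 °C) undergoes the intermolecular aldol addition to 7 anti to the vinyl group, giving the aldol lactone (3S,4R,5R)-3-[(3,4-dimethoxyphenyl)(hydroxy)methyl]-4-ethenyl-5-(l-menthyloxy)dihydrofuran-2(3H)-one F2. LiAlH4 reduction gives the vinyl triol (2R,3R)-2-[(3,4-dimethoxyphenyl)(hydroxy)methyl]-3-ethenylbutane-1,4-diol F3. Catalytic TsOH in CH2Cl2 closes ring A to the vinyl tetrahydrofuran [(2S,3R,4R)-2-(3,4-dimethoxyphenyl)-4-ethenyltetrahydrofuran-3-yl]methanol F4. Ozonolysis (O3, CH2Cl2/MeOH, −78 °C; Me2S) gives aldehyde 13, which closes to lactol 14.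

Step 8 (bridgehead enolate hydroxylation). The enolate may expel the β-alkoxide and open ring A, or may resist oxidation. The fallback sets out from 14 and comes back at 18, bypassing 15–17; it installs the C-1 oxygen by glycal-type epoxidation. Dehydration of 14 (MsCl, Et3N, CH2Cl2, 0 → 40 °C) gives the ring-fusion enol ether (5R,6S)-6-(3,4-dimethoxyphenyl)-3,7-dioxabicyclo[3.3.0]oct-1-ene F5. Dimethyldioxirane (acetone/CH2Cl2, −40 °C) epoxidises it on the only face that keeps the rings cis-fused, giving (1S,2R,5R,6S)-6-(3,4-dimethoxyphenyl)-1,2-epoxy-3,7-dioxabicyclo[3.3.0]octane F6. Hydrolysis of this anomeric epoxide (THF/H2O, NaHCO3) gives 18.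

Step 12 (SN1 closure of ring B). Ionisation next to the tertiary carbinol may give some C-2 endo epimer or pinacol-type rearrangement. The fallback sets out from 22 and comes back at 23; it closes the ring by a stereospecific SN2 reaction. The Cram-chelate epimer of 22 is isolated by chromatography: (3S,4R,5S)-5-(3,4-dimethoxyphenyl)-4-(hydroxymethyl)-3-{(R)-hydroxy[3-methoxy-4-(triisopropylsilyloxy)phenyl]methyl}tetrahydrofuran-3-ol F7. Selective sulfonylation of its primary alcohol (TsCl, pyridine, 0 °C) gives the primary monotosylate F8. NaH in THF at 0 °C then effects Williamson closure by the C-2 alkoxide on C-4 (5-exo-tet, retention at C-2) to give 23.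

## Further compounds

F1 | step 3 | (4S,5R)-4-ethenyl-5-(l-menthyloxy)dihydrofuran-2(3H)-one | O=C1O[C@@H](O[C@@H]2C[C@H](C)CC[C@H]2C(C)C)[C@H](C=C)C1
F2 | step 3 | (3S,4R,5R)-3-[(3,4-dimethoxyphenyl)(hydroxy)methyl]-4-ethenyl-5-(l-menthyloxy)dihydrofuran-2(3H)-one, carbinol epimers | O=C1O[C@@H](O[C@@H]2C[C@H](C)CC[C@H]2C(C)C)[C@H](C=C)[C@H]1C(O)c3ccc(OC)c(OC)c3
F3 | step 3 | (2R,3R)-2-[(3,4-dimethoxyphenyl)(hydroxy)methyl]-3-ethenylbutane-1,4-diol, carbinol epimers | OC[C@@H]([C@H](CO)C=C)C(O)c1ccc(OC)c(OC)c1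
F4 | step 3 | [(2S,3R,4R)-2-(3,4-dimethoxyphenyl)-4-ethenyltetrahydrofuran-3-yl]methanol | OC[C@@H]1[C@@H](c2ccc(OC)c(OC)c2)OC[C@@H]1C=C
F5 | step 8 | (5R,6S)-6-(3,4-dimethoxyphenyl)-3,7-dioxabicyclo[3.3.0]oct-1-ene | C1=C2CO[C@H](c3ccc(OC)c(OC)c3)[C@H]2CO1
F6 | step 8 | (1S,2R,5R,6S)-6-(3,4-dimethoxyphenyl)-1,2-epoxy-3,7-dioxabicyclo[3.3.0]octane | [C@H]12OC[C@@H]3[C@@H](c4ccc(OC)c(OC)c4)OC[C@]13O2
F7 | step 12 | (3S,4R,5S)-5-(3,4-dimethoxyphenyl)-4-(hydroxymethyl)-3-{(R)-hydroxy[3-methoxy-4-(triisopropylsilyloxy)phenyl]methyl}tetrahydrofuran-3-ol | OC[C@@H]1[C@@H](c2ccc(OC)c(OC)c2)OC[C@]1(O)[C@H](O)c1ccc(O[Si](C(C)C)(C(C)C)C(C)C)c(OC)c1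
F8 | step 12 | primary 4-methylbenzenesulfonate of F7 | Cc1ccc(cc1)S(=O)(=O)OC[C@@H]1[C@@H](c2ccc(OC)c(OC)c2)OC[C@]1(O)[C@H](O)c1ccc(O[Si](C(C)C)(C(C)C)C(C)C)c(OC)c1
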